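We start from amounts: 0.50 mM of free catalyst against 0.10 M each of left-handed and right-handed substrate, with coupling partner dissolving from the gas.

left-handed substrate 0.10 M; gas 4.3 mM (held); free catalyst 0.50 mM; right-handed substrate 0.10 M

    free catalyst + left-handed substrate ⇌ catalyst intermediate A (K1 = 9.6 M⁻¹, k1 = 3.4 M⁻¹ s⁻¹)
    gas ⇌ coupling partner, rate k2*(csat - [coupling partner]) (k2 = 0.010 s⁻¹, csat = 4.3 mM)
    coupling partner + free catalyst → spent catalyst (k3 = 0.12 M⁻¹ s⁻¹)
    coupling partner + catalyst intermediate B → free catalyst + right-handed product (k4 = 0.75 M⁻¹ s⁻¹)
    coupling partner + catalyst intermediate A → free catalyst + left-handed product (k5 = 17 M⁻¹ s⁻¹)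
    free catalyst + right-handed substrate ⇌ catalyst intermediate B (K6 = 27 M⁻¹, k6 = 11 M⁻¹ s⁻¹)

- the form that holds most of the catalyst when 20 % of the left-handed substrate and right-handed substrate together are converted (catalyst intermediate B / catalyst intermediate A / spent catalyst / free catalyst)
- its share of the catalyst then
- factor on the rate of making left-handed product when 20 % of the left-handed substrate and right-handed substrate together are converted if free catalyst is charged twice over
- factor on the rate when 20 % of the left-handed substrate and right-handed substrate together are converted if free catalyst is charged at 5.0 mM instead

Coupling partner both turns the catalyst over and destroys free catalyst, so we divide one rate by the other and it cancels. Binding runs at 1200 h⁻¹ per free catalyst, faster than catalyst intermediate A is consumed with coupling partner at saturation, so we hold [A], the concentration of catalyst intermediate A, at K[free catalyst][left-handed substrate], with K = 7.96 M⁻¹. Working with f, the fraction of left-handed substrate left, the spent share of the catalyst is −δ ln f. Here δ is the constant of deactivation over the constant of left-handed coupling times K times the catalyst charge, our death number: 1.77. It exceeds unity, so in this reckoning the catalyst of the flask charged at 0.50 mM is wholly spent with left-handed substrate remaining, at f = 56.9 %.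

The right-handed substrate reacts with selectivity factor 0.149, which puts f at 65.7 % at the asked conversion. We therefore commit to spent catalyst at 74.5 %, above half of the catalyst. Scaling δ with the charge gives active catalyst up by 4.92 on doubling and 36.3 at 5.0 mM.

Those factors hold coupling partner at saturation, and that is where one number may not be enough for the rates. In a flask charged at 5.0 mM, with the whole charge active and in equilibrium with the charged substrates, catalyst intermediate A consumes coupling partner at 0.0175 s⁻¹, more than the transfer coefficient 0.010 s⁻¹.

The forecast gives spent catalyst at 73 %, with rate factors 4.2 and 16.5, lower than our factors for active catalyst. Its ground for the share is: “Integrating gives about 0.36 mM spent, nearly independent of charge.”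

The simulation gives spent catalyst at 72.5 % after 3.22 h, with factors 4.23 and 16.5. In the flask charged at 0.50 mM, spent catalyst stands at 99.9 % after 15.0 h, with 57 % of the charged left-handed substrate still there, unbound, and our f for that end was 56.9 %. In the flask charged at 5.0 mM, δ is 0.177, and the rate factor of 16.5 is about half of our 36.3 for active catalyst, with 23.0 % of that flask's catalyst free at the same conversion.

(The numbers come from no measurement; no experiment stands behind them.)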